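## Retrosynthetic overview

1. The acrylic acid is unveiled last, by saponification, desilylation and Eschenmoser α-methylenation of a CH2CO2Et arm on ring carbon C2.
2. The side chain is cut at C2′–C3′: a B-alkyl Suzuki–Miyaura coupling joins a 5-vinyl oxane to an (E)-vinyl iodide that carries the (R)-carbinol (from 6-methylhept-5-en-2-one and pent-4-ynoic acid by Shapiro acylation, CBS reduction and Zr-catalysed carboalumination).
3. The only ring (oxane: O1, C2 acrylate-bearing, C3, C4, C5 side-chain-bearing, C6) is built in one flask by a formal [4+2] annulation: C3–C4 by radical allyl transfer to an iodo MEM ether, then C5–C6 by oxocarbenium–allylsilane closure.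
4. Enabling feature: C6 is an O-bound CH2 next to the C5 methine, so it can be an acetal-derived oxocarbenium carbon, while C5, whose side chain begins CH2–CH2, can be the γ-carbon of an allylsilane that leaves a vinyl handle; C3 is a primary carbon β to O1 and can be a radical; the 2,5-trans (diequatorial) pattern lets a chair closure relay C2 to C5.
5. C2 and its CH2CO2Et arm come from commercial ethyl (S)-4-chloro-3-hydroxybutanoate.

Key step: step 4

Remark: side-chain carbons are primed from C1′ at the ring; all starting materials and reagents named are taken as commercial.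

## Route

Step 1
Reactants: 1 ethyl (3S)-4-chloro-3-hydroxybutanoate
Product: 2 ethyl (3S)-3-hydroxy-4-iodobutanoate
Conditions: NaI, acetone, reflux
Reagents that add atoms: sodium iodide, [Na+].[I-]
Why: Finkelstein halide exchange (SN2 at the primary carbon, driven by precipitation of NaCl) should give the iodide needed as radical precursor; the carbinol centre is not touched.

Step 2
Reactants: 2 ethyl (3S)-3-hydroxy-4-iodobutanoate
Product: 3 ethyl (3S)-4-iodo-3-[(2-methoxyethoxy)methoxy]butanoate
Conditions: MEMCl, iPr2NEt, CH2Cl2, 0 °C → rt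
Reagents that add atoms: 2-methoxyethoxymethyl chloride (MEMCl), COCCOCCl
Why: Alkoxymethylation of the secondary alcohol under hindered-amine conditions (acetal protection) installs the O–CH2–O carbon that becomes ring C6; no stereocentre is affected.

Step 3
Reactants: 4 allyl phenyl sulfone [(prop-2-en-1-ylsulfonyl)benzene]
Product: 5 trimethyl[2-(phenylsulfonyl)but-3-en-1-yl]silane (racemic)
Conditions: n-BuLi, THF, −78 °C; then Me3SiCH2I, −78 → 0 °C
Reagents that add atoms: (iodomethyl)trimethylsilane, C[Si](C)(C)CI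
Why: α-Alkylation of the sulfone-stabilised allyl anion (SN2 on the α-silyl iodide) should give the β-silyl allyl sulfone; its stereocentre is racemic and is destroyed in step 4.

Step 4
Reactants: 3 ethyl (3S)-4-iodo-3-[(2-methoxyethoxy)methoxy]butanoate; 5 trimethyl[2-(phenylsulfonyl)but-3-en-1-yl]silane
Product: 7 ethyl 2-[(2R,5R)-5-ethenyloxan-2-yl]acetate, via allylsilane 6 (not isolated)
Conditions: 5 (2.5 equiv), (Bu3Sn)2 (1.2 equiv), hν (sunlamp), PhCF3, 35 °C; then CH2Cl2, −78 °C, SnCl4 (3 equiv), −78 → −40 °C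
Reagents that add atoms: none
Why: Proposed new method: in stage one Bu3Sn• (from (Bu3Sn)2, hν) abstracts iodine from 3, the primary C3 radical adds to the CH2= terminus of 5 and the adduct expels PhSO2• (SH2′ allyl transfer, the ditin returning PhSO2• to the chain), which forms C3–C4 and leaves allylsilane 6; in stage two SnCl4 chelates and ionises the MEM acetal to the oxocarbenium ion O1=C6H2+, which is captured by the γ-carbon C5 of the allylsilane with loss of Me3SiCl, forming C5–C6 and the vinyl group. The closest known reaction types are the ditin-mediated photochemical allylation of alkyl iodides with allyl sulfones (Keck-type allyl transfer) and the Lewis-acid cyclisation of MEM ethers onto π-nucleophiles (intramolecular Hosomi–Sakurai reaction); new are the silylmethyl-substituted allyl sulfone as donor of a nucleophilic allylsilane and the telescoping of both events into a formal [4+2] annulation. The oxane ring closes through a chair-like transition state in a mode that is 6-endo-trig for the oxocarbenium (C6=O1 inside the ring) and exo for the C5=C1′ alkene, the developing cation lying outside the ring, β to silicon. The new C5 stereocentre is set by the existing C2 centre: with CH2CO2Et equatorial the alkene should add with C1′ pseudo-equatorial, so the vinyl group ends equatorial and 2,5-trans, i.e. (2R,5R). The step needs chemoselective iodine abstraction and terminal addition (secured by the fast iodine transfer to tin and the unsubstituted CH2= of 5), ionisation of the acetal on the MEM side (secured by bidentate binding of SnCl4) and attack through C5 rather than C1′ (secured by the β-silicon effect and six- versus eight-membered ring size); the E/Z mixture of 6 converges on 7.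

Step 5
Reactants: 8 6-methylhept-5-en-2-one
Product: 9 N′-(6-methylhept-5-en-2-ylidene)-2,4,6-tri(propan-2-yl)benzenesulfonohydrazide
Conditions: 2,4,6-iPr3C6H2SO2NHNH2, MeOH, cat. HCl, rt
Reagents that add atoms: 2,4,6-tri(propan-2-yl)benzenesulfonohydrazide, NNS(=O)(=O)c1c(C(C)C)cc(C(C)C)cc1C(C)C
Why: Acid-catalysed condensation of the ketone with the sulfonyl hydrazide (hydrazone formation) should give the Shapiro precursor.

Step 6
Reactants: 10 pent-4-ynoic acid
Product: 11 N-methoxy-N-methylpent-4-ynamide
Conditions: CDI, CH2Cl2, rt; then MeNHOMe·HCl, rt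
Reagents that add atoms: N,O-dimethylhydroxylamine hydrochloride, CNOC.Cl
Why: Activation as the acyl imidazolide and aminolysis (Weinreb amide synthesis) should give the amide.

Step 7
Reactants: 9 N′-(6-methylhept-5-en-2-ylidene)-2,4,6-tri(propan-2-yl)benzenesulfonohydrazide (2.3 equiv); 11 N-methoxy-N-methylpent-4-ynamide
Product: 13 10-methyl-6-methylideneundec-9-en-1-yn-5-one, via vinyllithium 12 (not isolated)
Conditions: n-BuLi (2.05 equiv per 9), THF, −78 → 0 °C; then 11, −78 → −20 °C; cold aq. NH4Cl
Reagents that add atoms: none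
Why: Shapiro reaction (the hydrazone dianion forms on the methyl side and loses sulfinate and N2 to give the 2-lithio-1-alkene) followed by Weinreb ketone synthesis through the stable chelate should give the enone, one equivalent of 12 being consumed by the acetylenic C–H.

Step 8
Reactants: 13 10-methyl-6-methylideneundec-9-en-1-yn-5-one
Product: 14 (5R)-10-methyl-6-methylideneundec-9-en-1-yn-5-ol
Conditions: (S)-2-methyl-CBS-oxazaborolidine (0.2 equiv), catecholborane, toluene, −78 °C
Reagents that add atoms: none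
Why: Corey–Bakshi–Shibata reduction, in which the branched alkenyl group acts as the large substituent, should deliver hydride to the face that gives the (R)-allylic alcohol, by analogy with aryl ketone and enone reductions with the (S)-catalyst.

Step 9
Reactants: 14 (5R)-10-methyl-6-methylideneundec-9-en-1-yn-5-ol
Product: 15 tert-butyl(dimethyl){[(5R)-10-methyl-6-methylideneundec-9-en-1-yn-5-yl]oxy}silane
Conditions: TBSCl, imidazole, DMF, rt
Reagents that add atoms: tert-butyldimethylsilyl chloride, CC(C)(C)[Si](C)(C)Cl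
Why: Imidazole-promoted silylation of the secondary alcohol (silyl ether protection) should proceed without affecting the stereocentre.

Step 10
Reactants: 15 tert-butyl(dimethyl){[(5R)-10-methyl-6-methylideneundec-9-en-1-yn-5-yl]oxy}silane
Product: 17 tert-butyl{[(1E,5R)-1-iodo-2,10-dimethyl-6-methylideneundeca-1,9-dien-5-yl]oxy}dimethylsilane, via alkenylalane 16 (not isolated)
Conditions: AlMe3, Cp2ZrCl2 (0.25 equiv), CH2Cl2, 0 °C → rt; then I2, THF, −30 → 0 °C
Reagents that add atoms: trimethylaluminium, C[Al](C)C; iodine, II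
Why: Negishi zirconium-catalysed carboalumination (syn addition of Me–Al across the terminal alkyne, methyl to the internal carbon) and iodinolysis with retention should fix the (E)-trisubstituted vinyl iodide.

Step 11
Reactants: 7 ethyl 2-[(2R,5R)-5-ethenyloxan-2-yl]acetate; 17 tert-butyl{[(1E,5R)-1-iodo-2,10-dimethyl-6-methylideneundeca-1,9-dien-5-yl]oxy}dimethylsilane
Product: 19 ethyl 2-[(2R,5S)-5-[(3E,7R)-7-{[tert-butyl(dimethyl)silyl]oxy}-4,12-dimethyl-8-methylidenetrideca-3,11-dien-1-yl]oxan-2-yl]acetate, via alkylborane 18 (not isolated)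
Conditions: 9-BBN-H, THF, 0 °C → rt; then 17, Pd(dppf)Cl2 (5 mol%), AsPh3, Cs2CO3, DMF/H2O, rt
Reagents that add atoms: none
Why: Anti-Markovnikov hydroboration of the vinyl group and B-alkyl Suzuki–Miyaura coupling with retention of the (E)-geometry should join the two fragments; no stereocentre is touched (the C5 descriptor changes from R to S only through the priority rules).

Step 12
Reactants: 19 ethyl 2-[(2R,5S)-5-[(3E,7R)-7-{[tert-butyl(dimethyl)silyl]oxy}-4,12-dimethyl-8-methylidenetrideca-3,11-dien-1-yl]oxan-2-yl]acetate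
Product: 22 ethyl 2-[(2R,5S)-5-[(3E,7R)-7-{[tert-butyl(dimethyl)silyl]oxy}-4,12-dimethyl-8-methylidenetrideca-3,11-dien-1-yl]oxan-2-yl]prop-2-enoate, via Mannich base 20 (not isolated), via methiodide 21 (not isolated)
Conditions: LiN(iPr)2, THF, −78 °C; CH2=NMe2+ I−, −78 → 0 °C; MeI, CH2Cl2/MeOH, rt; DBU, CH2Cl2, rt
Reagents that add atoms: Eschenmoser's salt (N,N-dimethylmethyleneiminium iodide), C=[N+](C)C.[I-]
Why: Eschenmoser α-methylenation (ester enolate Mannich reaction, N-methylation, E1cB loss of Me3N) should convert the acetate arm into the acrylate, the enolate being kept at −78 °C to suppress β-elimination of the ring oxygen; C2 and C5 are not affected.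

Step 13
Reactants: 22 ethyl 2-[(2R,5S)-5-[(3E,7R)-7-{[tert-butyl(dimethyl)silyl]oxy}-4,12-dimethyl-8-methylidenetrideca-3,11-dien-1-yl]oxan-2-yl]prop-2-enoate
Product: 23 ethyl 2-[(2R,5S)-5-[(3E,7R)-7-hydroxy-4,12-dimethyl-8-methylidenetrideca-3,11-dien-1-yl]oxan-2-yl]prop-2-enoate
Conditions: Bu4NF, AcOH, THF, 0 °C → rt
Reagents that add atoms: none
Why: Fluoride-mediated cleavage of the silyl ether, buffered with acetic acid to spare the acrylate, should free the allylic alcohol.

Step 14
Reactants: 23 ethyl 2-[(2R,5S)-5-[(3E,7R)-7-hydroxy-4,12-dimethyl-8-methylidenetrideca-3,11-dien-1-yl]oxan-2-yl]prop-2-enoate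
Product: 24 2-[(2R,5S)-5-[(3E,7R)-7-hydroxy-4,12-dimethyl-8-methylidenetrideca-3,11-dien-1-yl]oxan-2-yl]prop-2-enoic acid
Conditions: LiOH, THF/H2O, rt; then 1 M HCl to pH 3–4
Reagents that add atoms: lithium hydroxide, [Li+].[OH-]
Why: Saponification of the ethyl ester (acyl–oxygen cleavage) and mild acidification should give the target acid with all stereocentres intact.

## Compound list

1 | ethyl (3S)-4-chloro-3-hydroxybutanoate | CCOC(=O)C[C@H](O)CCl | starting material
2 | ethyl (3S)-3-hydroxy-4-iodobutanoate | CCOC(=O)C[C@H](O)CI | intermediate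
3 | ethyl (3S)-4-iodo-3-[(2-methoxyethoxy)methoxy]butanoate | CCOC(=O)C[C@H](OCOCCOC)CI | intermediate
4 | allyl phenyl sulfone | C=CCS(=O)(=O)c1ccccc1 | starting material
5 | trimethyl[2-(phenylsulfonyl)but-3-en-1-yl]silane (racemic) | C=CC(C[Si](C)(C)C)S(=O)(=O)c1ccccc1 | intermediate
6 | ethyl (3R)-3-[(2-methoxyethoxy)methoxy]-8-(trimethylsilyl)oct-6-enoate (E/Z mixture) | CCOC(=O)C[C@H](OCOCCOC)CCC=CC[Si](C)(C)C | intermediate (not isolated)
7 | ethyl 2-[(2R,5R)-5-ethenyloxan-2-yl]acetate | C=C[C@H]1CC[C@H](CC(=O)OCC)OC1 | intermediate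
8 | 6-methylhept-5-en-2-one | CC(=O)CCC=C(C)C | starting material
9 | N′-(6-methylhept-5-en-2-ylidene)-2,4,6-tri(propan-2-yl)benzenesulfonohydrazide (C=N isomers) | CC(CCC=C(C)C)=NNS(=O)(=O)c1c(C(C)C)cc(C(C)C)cc1C(C)C | intermediate
10 | pent-4-ynoic acid | C#CCCC(=O)O | starting material
11 | N-methoxy-N-methylpent-4-ynamide | C#CCCC(=O)N(C)OC | intermediate
12 | (6-methylhepta-1,5-dien-2-yl)lithium | [Li]C(=C)CCC=C(C)C | intermediate (not isolated)
13 | 10-methyl-6-methylideneundec-9-en-1-yn-5-one | C#CCCC(=O)C(=C)CCC=C(C)C | intermediate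
14 | (5R)-10-methyl-6-methylideneundec-9-en-1-yn-5-ol | C=C(CCC=C(C)C)[C@H](O)CCC#C | intermediate
15 | tert-butyl(dimethyl){[(5R)-10-methyl-6-methylideneundec-9-en-1-yn-5-yl]oxy}silane | C=C(CCC=C(C)C)[C@H](O[Si](C)(C)C(C)(C)C)CCC#C | intermediate
16 | [(1E,5R)-5-{[tert-butyl(dimethyl)silyl]oxy}-2,10-dimethyl-6-methylideneundeca-1,9-dien-1-yl]dimethylalane | C=C(CCC=C(C)C)[C@H](O[Si](C)(C)C(C)(C)C)CC/C(C)=C/[Al](C)C | intermediate (not isolated)
17 | tert-butyl{[(1E,5R)-1-iodo-2,10-dimethyl-6-methylideneundeca-1,9-dien-5-yl]oxy}dimethylsilane | C=C(CCC=C(C)C)[C@H](O[Si](C)(C)C(C)(C)C)CC/C(C)=C/I | intermediate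
18 | ethyl 2-[(2R,5S)-5-[2-(9-borabicyclo[3.3.1]nonan-9-yl)ethyl]oxan-2-yl]acetate | B1(CC[C@H]2CC[C@H](CC(=O)OCC)OC2)C2CCCC1CCC2 | intermediate (not isolated)
19 | ethyl 2-[(2R,5S)-5-[(3E,7R)-7-{[tert-butyl(dimethyl)silyl]oxy}-4,12-dimethyl-8-methylidenetrideca-3,11-dien-1-yl]oxan-2-yl]acetate | C=C(CCC=C(C)C)[C@H](O[Si](C)(C)C(C)(C)C)CC/C(C)=C/CC[C@H]1CC[C@H](CC(=O)OCC)OC1 | intermediate
20 | ethyl 3-(dimethylamino)-2-[(2R,5S)-5-[(3E,7R)-7-{[tert-butyl(dimethyl)silyl]oxy}-4,12-dimethyl-8-methylidenetrideca-3,11-dien-1-yl]oxan-2-yl]propanoate (both epimers at the new α-carbon) | C=C(CCC=C(C)C)[C@H](O[Si](C)(C)C(C)(C)C)CC/C(C)=C/CC[C@H]1CC[C@H](C(CN(C)C)C(=O)OCC)OC1 | intermediate (not isolated)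
21 | trimethylammonium iodide of 20 (N-methylated Mannich base) | C=C(CCC=C(C)C)[C@H](O[Si](C)(C)C(C)(C)C)CC/C(C)=C/CC[C@H]1CC[C@H](C(C[N+](C)(C)C)C(=O)OCC)OC1.[I-] | intermediate (not isolated)
22 | ethyl 2-[(2R,5S)-5-[(3E,7R)-7-{[tert-butyl(dimethyl)silyl]oxy}-4,12-dimethyl-8-methylidenetrideca-3,11-dien-1-yl]oxan-2-yl]prop-2-enoate | C=C(CCC=C(C)C)[C@H](O[Si](C)(C)C(C)(C)C)CC/C(C)=C/CC[C@H]1CC[C@H](C(=C)C(=O)OCC)OC1 | intermediate
23 | ethyl 2-[(2R,5S)-5-[(3E,7R)-7-hydroxy-4,12-dimethyl-8-methylidenetrideca-3,11-dien-1-yl]oxan-2-yl]prop-2-enoate | C=C(CCC=C(C)C)[C@H](O)CC/C(C)=C/CC[C@H]1CC[C@H](C(=C)C(=O)OCC)OC1 | intermediate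
24 | 2-[(2R,5S)-5-[(3E,7R)-7-hydroxy-4,12-dimethyl-8-methylidenetrideca-3,11-dien-1-yl]oxan-2-yl]prop-2-enoic acid | C=C(CCC=C(C)C)[C@H](O)CC/C(C)=C/CC[C@H]1CC[C@H](C(=C)C(=O)O)OC1 | target

## Step count and risks

Total step count: 14 (steps 1–4 ring fragment, steps 5–10 side-chain fragment, steps 11–14 union and endgame).
Longest linear sequence: 9 steps (5, 7, 8, 9, 10, 11, 12, 13, 14, starting from 8).

Steps most likely to fail:

1. Step 4 (Proposed new method). The primary radical may add too slowly to the α-branched allyl sulfone, with stannyl radicals attacking 5 instead. In the second stage tin residues may intercept SnCl4, so that the acetal ionises on the wrong side (loss of the MEM group) or the allylsilane is protodesilylated. The facial selectivity of the ring closure may also be lower than assumed. The fallback is stepwise and uses known chemistry. It sets out from 3, which is allylated with allylSnBu3 (AIBN, PhH, 80 °C, Keck radical allylation) to give ethyl (3R)-3-[(2-methoxyethoxy)methoxy]hept-6-enoate F1. Cross-metathesis of F1 with allyltrimethylsilane (second-generation Grubbs catalyst, CH2Cl2, 40 °C) should give allylsilane 6, now isolated and free of tin. Cyclisation of 6 with SnCl4 (CH2Cl2, −78 °C) then gives 7, where the route is rejoined.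

2. Step 12. The ester enolate may undergo β-elimination of the ring oxygen (opening of the oxane), or the ammonium salt may eliminate incompletely. The fallback avoids the ester enolate. It sets out from 19, which is reduced with iBu2AlH (CH2Cl2, −78 °C) to 2-[(2R,5S)-5-[(3E,7R)-7-{[tert-butyl(dimethyl)silyl]oxy}-4,12-dimethyl-8-methylidenetrideca-3,11-dien-1-yl]oxan-2-yl]acetaldehyde F2. Amine-catalysed α-methylenation (aqueous HCHO, pyrrolidine, propionic acid, iPrOH, 45 °C) should give 2-[(2R,5S)-5-[(3E,7R)-7-{[tert-butyl(dimethyl)silyl]oxy}-4,12-dimethyl-8-methylidenetrideca-3,11-dien-1-yl]oxan-2-yl]prop-2-enal F3. Pinnick oxidation (NaClO2, NaH2PO4, 2-methylbut-2-ene, tBuOH/H2O) gives 2-[(2R,5S)-5-[(3E,7R)-7-{[tert-butyl(dimethyl)silyl]oxy}-4,12-dimethyl-8-methylidenetrideca-3,11-dien-1-yl]oxan-2-yl]prop-2-enoic acid F4. Desilylation with Bu4NF then gives 24 directly, so steps 13 and 14 are not needed.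

3. Step 8. Facial discrimination between two flexible chains of similar size may be insufficient, and conjugate reduction of the α-methylene ketone may compete. The fallback makes the C–C bond and the carbinol centre together instead of reducing a ketone. It sets out from 8, which is enolised kinetically on the methyl side (KN(SiMe3)2, THF, −78 °C) and trapped with PhNTf2 to give 6-methylhepta-1,5-dien-2-yl trifluoromethanesulfonate F5. F5 is coupled with commercial pent-4-ynal in a catalytic enantioselective Nozaki–Hiyama–Kishi reaction (CrCl2, NiCl2, a chiral oxazoline–sulfonamide ligand, Mn powder, Me3SiCl, MeCN), the ligand antipode being chosen for the (R)-carbinol. After desilylating work-up this should give 14, where the route is rejoined at step 9.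

Further compounds
F1 | step 4 | ethyl (3R)-3-[(2-methoxyethoxy)methoxy]hept-6-enoate | CCOC(=O)C[C@H](OCOCCOC)CCC=C
F2 | step 12 | 2-[(2R,5S)-5-[(3E,7R)-7-{[tert-butyl(dimethyl)silyl]oxy}-4,12-dimethyl-8-methylidenetrideca-3,11-dien-1-yl]oxan-2-yl]acetaldehyde | C=C(CCC=C(C)C)[C@H](O[Si](C)(C)C(C)(C)C)CC/C(C)=C/CC[C@H]1CC[C@H](CC=O)OC1
F3 | step 12 | 2-[(2R,5S)-5-[(3E,7R)-7-{[tert-butyl(dimethyl)silyl]oxy}-4,12-dimethyl-8-methylidenetrideca-3,11-dien-1-yl]oxan-2-yl]prop-2-enal | C=C(CCC=C(C)C)[C@H](O[Si](C)(C)C(C)(C)C)CC/C(C)=C/CC[C@H]1CC[C@H](C(=C)C=O)OC1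
F4 | step 12 | 2-[(2R,5S)-5-[(3E,7R)-7-{[tert-butyl(dimethyl)silyl]oxy}-4,12-dimethyl-8-methylidenetrideca-3,11-dien-1-yl]oxan-2-yl]prop-2-enoic acid | C=C(CCC=C(C)C)[C@H](O[Si](C)(C)C(C)(C)C)CC/C(C)=C/CC[C@H]1CC[C@H](C(=C)C(=O)O)OC1
F5 | step 8 | 6-methylhepta-1,5-dien-2-yl trifluoromethanesulfonate | C=C(CCC=C(C)C)OS(=O)(=O)C(F)(F)F
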